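## Retrosynthetic overview

1. The tetronic acid ring is formed last. It is opened at its lactone O1–C5 bond: a β-keto carboxylate oxygen attacks an alkyne 5-exo-dig. The carboxylate comes from CO2 and an ethyl alkynyl ketone.
2. The ynone comes from a terminal alkyne carrying the (S)-propargylic methyl centre and a propionyl Weinreb amide. The alkyne comes from an (S)-2-methyl primary alcohol by oxidation and one-carbon homologation.
3. The (S)-methyl centre comes from hydroxyl-directed asymmetric hydrogenation of an E-allylic alcohol, made by allylic oxidation of the terminal prenyl unit.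
4. The furan ring is bought. It is attached as 3-furylmethyl bromide to the hydroborated vinyl group of (R)-nerolidol (sp3–sp3 Suzuki coupling).
5. (R)-Nerolidol comes from (2E,6E)-farnesol. Sharpless epoxidation sets the C3–O bond (the transient oxirane is the first ring formed), and the epoxide is then opened reductively. The E-alkene and all 15 chain carbons come from farnesol.

Locants C1–C12 below are farnesane locants: C3 is the carbinol carbon, C11 the methyl-bearing methine, C12 the ylidene CH.

Assumption: the facial sense of step 6 is deduced from the (S)-BINAP/geraniol → (R)-citronellol precedent. If analysis showed the C11 epimer, (R)-BINAP would be used instead.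

## Route

Step 1
Reactants: 1 (2E,6E)-farnesol
Product: 2 (2R,3R)-2,3-epoxyfarnesol
Conditions: Ti(OiPr)4 (10 mol %), D-(−)-diisopropyl tartrate (12 mol %), t-BuOOH (2 equiv, decane), 4 Å MS, CH2Cl2, −20 °C
Reagents that add atoms: tert-butyl hydroperoxide, CC(C)(C)OO
Why: Sharpless asymmetric epoxidation: the titanium tartrate complex binds the allylic OH, so only the C2=C3 alkene reacts, and D-(−)-tartrate gives the (2R,3R) epoxide (mirror image of L-(+)-tartrate/geraniol → 2S,3S), which creates the C3–O bond of the target in the right configuration.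

Step 2
Reactants: 2 (2R,3R)-2,3-epoxyfarnesol
Product: 4 (3R,6E)-nerolidol, via epoxy iodide 3 (not isolated)
Conditions: PPh3, I2, imidazole, THF, 0 °C; then Zn dust, EtOH, 50 °C
Reagents that add atoms: none
Why: Appel-type iodination of the primary alcohol followed by zinc-induced reductive β-elimination (Boord-type fragmentation) breaks only the C1–I and C2–O bonds, so the tertiary C3–O stereocentre passes unchanged into the vinyl carbinol.

Step 3
Reactants: 5 furan-3-ylmethanol
Product: 6 3-(bromomethyl)furan
Conditions: PBr3 (0.4 equiv), Et2O, −10 to 0 °C; used at once as the ether solution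
Reagents that add atoms: phosphorus tribromide, BrP(Br)Br
Why: SN2 bromination of a primary furylmethyl alcohol through its phosphite ester, a standard preparation of this labile bromide.

Step 4
Reactants: 4 (3R,6E)-nerolidol; 6 3-(bromomethyl)furan
Product: 8 (4S,7E)-1-(furan-3-yl)-4,8,12-trimethyltrideca-7,11-dien-4-ol, via B-alkyl-9-BBN borane 7 (not isolated)
Conditions: 9-BBN dimer (1.1 equiv), THF, 0 °C → rt; then 6 (1.3 equiv), PdCl2(dppf) (5 mol %), K3PO4 (3 M aq), DMF, rt
Reagents that add atoms: none
Why: Anti-Markovnikov hydroboration by 9-BBN picks the only monosubstituted alkene, and B-alkyl Suzuki–Miyaura coupling with the β-hydrogen-free furylmethyl bromide forms the sp3–sp3 bond without touching C3 (R becomes S only through a change of CIP ranks).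

Step 5
Reactants: 8 (4S,7E)-1-(furan-3-yl)-4,8,12-trimethyltrideca-7,11-dien-4-ol
Product: 9 (2E,6E,10S)-13-(furan-3-yl)-2,6,10-trimethyltrideca-2,6-diene-1,10-diol
Conditions: SeO2 (0.3 equiv), t-BuOOH (3 equiv), salicylic acid (0.1 equiv), CH2Cl2, 0 °C, stopped at about 60 % conversion, 8 recycled
Reagents that add atoms: tert-butyl hydroperoxide, CC(C)(C)OO; selenium dioxide (oxygen relay), O=[Se]=O
Why: Riley allylic oxidation in its catalytic form (ene reaction, then [2,3]-sigmatropic shift) hydroxylates the E-methyl group of the more accessible terminal gem-dimethyl alkene and gives the E-allylic alcohol, while partial conversion spares the internal alkene and the furan.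

Step 6
Reactants: 9 (2E,6E,10S)-13-(furan-3-yl)-2,6,10-trimethyltrideca-2,6-diene-1,10-diol
Product: 10 (2S,6E,10S)-13-(furan-3-yl)-2,6,10-trimethyltridec-6-ene-1,10-diol
Conditions: Ru(OAc)2[(S)-BINAP] (0.5 mol %), H2 (100 atm), MeOH, 20 °C
Reagents that add atoms: none
Why: Noyori hydroxyl-directed asymmetric hydrogenation: only the allylic-alcohol alkene chelates to ruthenium, so the isolated C6=C7 alkene (bishomoallylic to the tertiary OH) and the furan stay intact, and H2 is added to the same face relative to CH2OH as in geraniol → (R)-citronellol, which sets C11 as S.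

Step 7
Reactants: 10 (2S,6E,10S)-13-(furan-3-yl)-2,6,10-trimethyltridec-6-ene-1,10-diol
Product: 12 (4S,7E,12S)-1-(furan-3-yl)-4,8,12-trimethyltetradec-7-en-13-yn-4-ol, via aldehyde 11 (not isolated)
Conditions: PhI(OAc)2 (1.1 equiv), TEMPO (10 mol %), CH2Cl2, rt; then MeOH, K2CO3 (5 equiv), dimethyl (1-diazo-2-oxopropyl)phosphonate (1.5 equiv), 0 °C → rt
Reagents that add atoms: dimethyl (1-diazo-2-oxopropyl)phosphonate, CC(=O)C(=[N+]=[N-])P(=O)(OC)OC
Why: TEMPO/PhI(OAc)2 oxidation stops at the aldehyde and ignores the tertiary OH, and Ohira–Bestmann (Seyferth–Gilbert) homologation turns the unpurified α-chiral aldehyde into the terminal alkyne at 0 °C before it can epimerise.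

Step 8
Reactants: 12 (4S,7E,12S)-1-(furan-3-yl)-4,8,12-trimethyltetradec-7-en-13-yn-4-ol; 13 N-methoxy-N-methylpropanamide
Product: 15 (6S,10E,14S)-17-(furan-3-yl)-14-hydroxy-6,10,14-trimethylheptadec-10-en-4-yn-3-one, via dilithio acetylide alkoxide 14 (not isolated)
Conditions: n-BuLi (2.05 equiv), THF, −78 °C; then 13 (1.2 equiv), −78 → −20 °C; inverse quench into cold pH 5 buffer
Reagents that add atoms: none
Why: Weinreb ketone synthesis with a lithium acetylide: the chelated tetrahedral adduct blocks over-addition, the second equivalent of n-BuLi only masks the tertiary OH, neither the furan nor the propargylic C11–H is metalated at −78 °C, and the cold acidic quench stops the released amine from adding to the ynone.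

Step 9
Reactants: 15 (6S,10E,14S)-17-(furan-3-yl)-14-hydroxy-6,10,14-trimethylheptadec-10-en-4-yn-3-one
Product: 17 (5Z)-5-[(2S,6E,10S)-13-(furan-3-yl)-10-hydroxy-2,6,10-trimethyltridec-6-en-1-ylidene]-4-hydroxy-3-methylfuran-2(5H)-one (CNP0217216.2), via beta-keto carboxylate 16 (not isolated)
Conditions: AgO2CPh (10 mol %), MTBD (2.5 equiv, pre-saturated with CO2 before 15 is added), CO2 (1.0 MPa), MeCN, 25 °C; then 1 M HCl, 0 °C
Reagents that add atoms: carbon dioxide, O=C=O
Why: Proposed new method: the guanidine reversibly enolises the propionyl CH2 (kinetically and thermodynamically more acidic than the tertiary propargylic C11–H), the enolate is C-carboxylated by CO2, and monovalent silver π-activates the alkyne so that the carboxylate oxygen closes the O1–C5 bond 5-exo-dig by anti-oxyargentation; protodeargentation with retention places C11 cis to O1 (Z), formation of the stable tetronate anion drains the unfavourable carboxylation equilibrium, and the enolised 1,3-dicarbonyl no longer polarises the alkyne as a Michael acceptor, so 6-endo pyrone closure is disfavoured; the closest known reaction type is the silver-catalysed carboxylative cyclisation of simple conjugated ynones, alkynyl ketones and propargylic alcohols or amines with CO2, and the new element is its use on a fully aliphatic propionyl ynone with a base-labile tertiary propargylic stereocentre, a free tertiary alcohol and a furan, with the base pre-loaded with CO2 to keep free guanidine low.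

## Compound list

1 | (2E,6E)-farnesol | CC(C)=CCC/C(C)=C/CC/C(C)=C/CO | starting material
2 | (2R,3R)-2,3-epoxyfarnesol | CC(C)=CCC/C(C)=C/CC[C@@]1(C)O[C@@H]1CO | intermediate
3 | (2S,3R)-2,3-epoxyfarnesyl iodide (same spatial arrangement as 2) | CC(C)=CCC/C(C)=C/CC[C@@]1(C)O[C@@H]1CI | intermediate
4 | (3R,6E)-nerolidol | CC(C)=CCC/C(C)=C/CC[C@@](C)(O)C=C | intermediate
5 | furan-3-ylmethanol | OCc1ccoc1 | starting material
6 | 3-(bromomethyl)furan | BrCc1ccoc1 | intermediate
7 | B-[(3S,6E)-3-hydroxy-3,7,11-trimethyldodeca-6,10-dien-1-yl]-9-borabicyclo[3.3.1]nonane (drawn with free OH) | CC(C)=CCC/C(C)=C/CC[C@@](C)(O)CCB1C2CCCC1CCC2 | intermediate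
8 | (4S,7E)-1-(furan-3-yl)-4,8,12-trimethyltrideca-7,11-dien-4-ol | CC(C)=CCC/C(C)=C/CC[C@@](C)(O)CCCc1ccoc1 | intermediate
9 | (2E,6E,10S)-13-(furan-3-yl)-2,6,10-trimethyltrideca-2,6-diene-1,10-diol | OC/C(C)=C/CC/C(C)=C/CC[C@@](C)(O)CCCc1ccoc1 | intermediate
10 | (2S,6E,10S)-13-(furan-3-yl)-2,6,10-trimethyltridec-6-ene-1,10-diol | OC[C@@H](C)CCC/C(C)=C/CC[C@@](C)(O)CCCc1ccoc1 | intermediate
11 | (2S,6E,10S)-13-(furan-3-yl)-10-hydroxy-2,6,10-trimethyltridec-6-enal | O=C[C@@H](C)CCC/C(C)=C/CC[C@@](C)(O)CCCc1ccoc1 | intermediate
12 | (4S,7E,12S)-1-(furan-3-yl)-4,8,12-trimethyltetradec-7-en-13-yn-4-ol | C#C[C@@H](C)CCC/C(C)=C/CC[C@@](C)(O)CCCc1ccoc1 | intermediate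
13 | N-methoxy-N-methylpropanamide | CCC(=O)N(C)OC | starting material
14 | dilithio acetylide alkoxide of 12 | [Li]C#C[C@@H](C)CCC/C(C)=C/CC[C@@](C)(O[Li])CCCc1ccoc1 | intermediate
15 | (6S,10E,14S)-17-(furan-3-yl)-14-hydroxy-6,10,14-trimethylheptadec-10-en-4-yn-3-one | CCC(=O)C#C[C@@H](C)CCC/C(C)=C/CC[C@@](C)(O)CCCc1ccoc1 | intermediate
16 | (6S,10E,14S)-17-(furan-3-yl)-14-hydroxy-2,6,10,14-tetramethyl-3-oxoheptadec-10-en-4-ynoic acid (present as its MTBD-H salt, C2 epimers, drawn as the free acid) | CC(C(=O)O)C(=O)C#C[C@@H](C)CCC/C(C)=C/CC[C@@](C)(O)CCCc1ccoc1 | intermediate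
17 | (5Z)-5-[(2S,6E,10S)-13-(furan-3-yl)-10-hydroxy-2,6,10-trimethyltridec-6-en-1-ylidene]-4-hydroxy-3-methylfuran-2(5H)-one | CC1=C(O)/C(=C/[C@@H](C)CCC/C(C)=C/CC[C@@](C)(O)CCCc2ccoc2)OC1=O | target

## Step count and risks

Total steps: 9. Longest linear sequence: 8 (steps 1, 2, 4, 5, 6, 7, 8, 9 from farnesol).

**Step 9, the proposed new step.**
- Three things can go wrong. Base-induced ynone → allenone isomerisation would scramble C11. Closure could go 6-endo to the 4-hydroxy-2-pyrone. Intermediate 16 could decarboxylate back to 15.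
- The fallback uses known chemistry. It sets out from aldehyde 11 (made from 10 by the first half of step 7 and used crude) and comes back at 17.
- O-Methylation of commercial 3-methyltetronic acid (Me2SO4, K2CO3, acetone) gives 4-methoxy-3-methylfuran-2(5H)-one F1.
- Its lithium dienolate (LDA, THF, −78 °C, 2.2 equiv to cover the free OH) adds through C5 to 11 and gives the aldol adduct F2. This is a diastereomer mixture, but both new centres are erased later.
- Ac2O/pyridine acetylates only the secondary carbinol and gives the acetate F3.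
- DBU (toluene, rt) eliminates by E1cB to the thermodynamically preferred (Z)-ylidene O-methyl tetronate F4.
- n-PrSLi in HMPA removes the O-methyl group by SN2 attack, and mild acid work-up gives 17.

**Step 6.**
- A 2-methyl-substituted allylic alcohol is a less proven substrate for Ru(OAc)2(BINAP) than geraniol. The ee may be lower, and isomerisation to the aldehyde may compete.
- The fallback replaces metal-directed hydrogenation by biocatalysis. It sets out from 9 and comes back at 10.
- MnO2 (CH2Cl2, rt) gives the (2E,6E)-enal F5.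
- An ene-reductase of the old-yellow-enzyme family (OYE2, or fermenting baker's yeast) with glucose/glucose dehydrogenase NADPH recycling reduces only the activated C10=C11 bond. This gives the (S)-aldehyde 11.
- An alcohol dehydrogenase in the same pot reduces 11 at once to 10.

**Step 4.**
- The sp3–sp3 Suzuki coupling can fail in three ways: homocoupling or hydrolysis of the labile bromide, and β-hydride elimination of the alkylpalladium.
- The fallback replaces palladium catalysis by a copper-catalysed Grignard displacement. It sets out from 4 (through the same borane 7) and comes back at 8.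
- NaOH/H2O2 oxidation of 7 gives the (3R,6E)-1,3-diol F6.
- TsCl/pyridine (0 °C) gives the primary tosylate F7.
- Bromide 6 and Mg turnings (THF, 0 °C) give 3-furylmethylmagnesium bromide F8.
- Three equivalents of F8 with Li2CuCl4 (5 mol %, THF, −20 °C) displace the tosylate and give 8. The first equivalent is consumed by the tertiary OH.

Further compounds
F1 | step 9 | 4-methoxy-3-methylfuran-2(5H)-one | COC1=C(C)C(=O)OC1
F2 | step 9 | 5-[(2S,6E,10S)-13-(furan-3-yl)-1,10-dihydroxy-2,6,10-trimethyltridec-6-en-1-yl]-4-methoxy-3-methylfuran-2(5H)-one (mixture at ring C5 and C1') | COC1=C(C)C(=O)OC1C(O)[C@@H](C)CCC/C(C)=C/CC[C@@](C)(O)CCCc1ccoc1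
F3 | step 9 | C1'-acetate of F2 | COC1=C(C)C(=O)OC1C(OC(C)=O)[C@@H](C)CCC/C(C)=C/CC[C@@](C)(O)CCCc1ccoc1
F4 | step 9 | (5Z)-5-[(2S,6E,10S)-13-(furan-3-yl)-10-hydroxy-2,6,10-trimethyltridec-6-en-1-ylidene]-4-methoxy-3-methylfuran-2(5H)-one | CC1=C(OC)/C(=C/[C@@H](C)CCC/C(C)=C/CC[C@@](C)(O)CCCc2ccoc2)OC1=O
F5 | step 6 | (2E,6E,10S)-13-(furan-3-yl)-10-hydroxy-2,6,10-trimethyltrideca-2,6-dienal | O=C/C(C)=C/CC/C(C)=C/CC[C@@](C)(O)CCCc1ccoc1
F6 | step 4 | (3R,6E)-3,7,11-trimethyldodeca-6,10-diene-1,3-diol | CC(C)=CCC/C(C)=C/CC[C@@](C)(O)CCO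
F7 | step 4 | (3R,6E)-3-hydroxy-3,7,11-trimethyldodeca-6,10-dien-1-yl 4-methylbenzenesulfonate | CC(C)=CCC/C(C)=C/CC[C@@](C)(O)CCOS(=O)(=O)c1ccc(C)cc1
F8 | step 4 | 3-furylmethylmagnesium bromide | Br[Mg]Cc1ccoc1
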